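The route rests on cutting the C3=C4 double bond of the 2H-pyran ring (chromene numbering O1, C2, C3, C4, C4a). C4 is traced to the formyl carbon of 2,6-dihydroxy-4-methoxybenzaldehyde. Its two hydroxyls are symmetry-equivalent, so whichever is alkylated becomes O1 and the other becomes the C5 oxygen, and no isomeric chromene can arise. Ring-closing metathesis then forms the C3=C4 bond and the pyran ring in one operation with loss of ethylene. The precursor is a styrene flanked by a 1,1-dimethylallyl ether and a MOM ether, with methoxy para to the vinyl group. The MOM group avoids a fragile vinylphenol and later steers lithiation to C6 for attachment of the 4-methoxycinnamoyl unit.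

Key step: step 6

Remark on locants: the ring-closure precursor is the MOM ether of 5-methoxy-3-[(2-methylbut-3-en-2-yl)oxy]-2-vinylphenol. The tertiary allyl ether stands at C3, ortho to the vinyl group, and the methoxy group at C5, para to it. With these two locants exchanged the alkenes could not reach each other.

Remark on handling: every intermediate that holds the tertiary allyl aryl ether is sensitive to acid and heat. It is assumed to be kept below 40 °C and chromatographed on Et3N-deactivated silica.

Step 1
Reactants: 1 2,4,6-trihydroxybenzaldehyde
Product: 2 2,6-dihydroxy-4-methoxybenzaldehyde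
Conditions: Me2SO4 (1.0 equiv), K2CO3 (1.0 equiv), acetone, 0 °C → rt
Reagents that add atoms: dimethyl sulfate, COS(=O)(=O)OC
Why: Williamson-type O-methylation under substrate control: the 4-OH is para to the formyl group and is the only hydroxyl not tied to the carbonyl oxygen by a hydrogen bond, so it is the most acidic and the most nucleophilic once deprotonated, and one equivalent of the hard electrophile Me2SO4 should cap it on oxygen and leave the symmetric diol 2.

Step 2
Reactants: 2 2,6-dihydroxy-4-methoxybenzaldehyde; 3 3-chloro-3-methylbut-1-yne
Product: 4 2-hydroxy-4-methoxy-6-[(2-methylbut-3-yn-2-yl)oxy]benzaldehyde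
Conditions: 3 (1.1 equiv), DBU (1.2 equiv), CuCl2·2H2O (1 mol%), MeCN, 0 °C → rt
Reagents that add atoms: none
Why: Copper-catalysed propargylic substitution (O-alkylation of a phenoxide by a tertiary propargylic chloride through a copper acetylide that ionises to an allenylidene-type electrophile), the standard entry to aryl 1,1-dimethylpropargyl ethers and well suited to electron-poor phenols; the two hydroxyls of 2 are equivalent, so only one mono-ether can form, and the hydroxyl left over is hydrogen-bonded to the formyl oxygen and crowded, which should hold back a second alkylation.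

Step 3
Reactants: 4 2-hydroxy-4-methoxy-6-[(2-methylbut-3-yn-2-yl)oxy]benzaldehyde
Product: 5 2-hydroxy-4-methoxy-6-[(2-methylbut-3-en-2-yl)oxy]benzaldehyde
Conditions: H2 (1 atm), Pd/CaCO3 poisoned with Pb(OAc)2, quinoline, EtOAc, rt, stopped after one equivalent of H2
Reagents that add atoms: none
Why: Lindlar-type semihydrogenation: on the lead- and quinoline-poisoned palladium surface the terminal alkyne binds and takes up H2 far faster than the alkene it gives, and aldehyde, phenol and aryl ethers are inert at 1 atm and room temperature.

Step 4
Reactants: 5 2-hydroxy-4-methoxy-6-[(2-methylbut-3-en-2-yl)oxy]benzaldehyde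
Product: 7 4-methoxy-2-(methoxymethoxy)-6-[(2-methylbut-3-en-2-yl)oxy]benzaldehyde, via sodium phenolate 6 (not isolated)
Conditions: NaH (1.1 equiv), THF–DMF, 0 °C; then MOMCl (1.2 equiv), 0 °C → rt
Reagents that add atoms: chloromethyl methyl ether (MOMCl), COCCl; sodium hydride, [Na+].[H-] (sodium in 6 only)
Why: Williamson-type ether synthesis with an α-chloro ether: irreversible deprotonation by NaH breaks the hydrogen-bond chelate that makes this phenol unreactive toward amine bases, the phenolate 6 is captured on oxygen by the very reactive MOMCl, and the cold basic medium does not touch the acid- and heat-sensitive tertiary allyl ether.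

Step 5
Reactants: 7 4-methoxy-2-(methoxymethoxy)-6-[(2-methylbut-3-en-2-yl)oxy]benzaldehyde
Product: 8 2-ethenyl-5-methoxy-1-(methoxymethoxy)-3-[(2-methylbut-3-en-2-yl)oxy]benzene
Conditions: MePPh3Br (1.5 equiv), KOtBu (1.4 equiv), THF, 0 °C; then 7, 0 °C → rt
Reagents that add atoms: methyltriphenylphosphonium bromide, C[P+](c1ccccc1)(c1ccccc1)c1ccccc1.[Br-]
Why: Wittig methylenation: the small, unstabilised ylide Ph3P=CH2 adds readily even to electron-rich 2,6-dialkoxybenzaldehydes, and because the phenol is already masked no ylide is lost to an acidic proton, no phenolate deactivates the carbonyl group and the product is a storable dialkoxystyrene instead of a polymerisation-prone vinylphenol.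

Step 6
Reactants: 8 2-ethenyl-5-methoxy-1-(methoxymethoxy)-3-[(2-methylbut-3-en-2-yl)oxy]benzene
Product: 9 7-methoxy-5-(methoxymethoxy)-2,2-dimethyl-2H-chromene
Conditions: (H2IMes)(PCy3)Cl2Ru=CHPh (second-generation Grubbs catalyst, 5 mol%), degassed CH2Cl2 (0.005 M), 40 °C, slow Ar purge
Reagents that add atoms: none
Why: Olefin metathesis by the Chauvin mechanism: loss of PCy3 gives a 14-electron ruthenium alkylidene that exchanges with one terminal =CH2 of 8, the tethered alkylidene adds to the second alkene in a [2+2] fashion to a ruthenacyclobutane, and cycloreversion releases 9 and Ru=CH2, which carries the chain while ethylene leaves with the argon stream. The closest known reaction type is the ring-closing metathesis of 2-vinylaryl allyl ethers to 2H-chromenes. The one ring closed is the six-membered pyran, formed by joining C3 (the inner vinyl carbon on C2) to C4 (the former formyl carbon) as an endocyclic, necessarily cis alkene; no stereocentre is created. The two methyl groups on C2 and the rigid ortho arrangement on the arene keep the two alkenes close together (Thorpe–Ingold effect), which should offset the steric cost of an alkene on a quaternary carbon and of a doubly ortho-substituted styrene. The step needs chemoselectivity for closure over oligomerisation, over [3,3] shift or ionisation of the tertiary allyl aryl ether and over alkene migration: high dilution, 40 °C and a neutral aprotic medium answer the first three, and since neither alkene has an allylic hydrogen there is nothing for a ruthenium hydride to isomerise. Regiochemistry is no issue, because only the oxygen alkylated in step 2 carries an alkene and the other is a MOM ether that can neither bind nor protonate the catalyst.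

Step 7
Reactants: 10 (E)-4-methoxycinnamic acid
Product: 12 (E)-N-methoxy-3-(4-methoxyphenyl)-N-methylprop-2-enamide, via acyl imidazole 11 (not isolated)
Conditions: CDI (1.1 equiv), CH2Cl2, rt; then MeNH(OMe)·HCl (1.2 equiv), rt
Reagents that add atoms: N,O-dimethylhydroxylamine hydrochloride, CNOC.Cl; 1,1'-carbonyldiimidazole, O=C(n1ccnc1)n1ccnc1 (imidazolyl group in 11 only)
Why: Carboxyl activation with CDI followed by aminolysis (Weinreb amide synthesis): loss of CO2 drives formation of acyl imidazole 11, the imidazole released frees the amine from its hydrochloride, and the neutral conditions leave the E alkene untouched.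

Step 8
Reactants: 9 7-methoxy-5-(methoxymethoxy)-2,2-dimethyl-2H-chromene; 12 (E)-N-methoxy-3-(4-methoxyphenyl)-N-methylprop-2-enamide
Product: 15 (E)-1-[7-methoxy-5-(methoxymethoxy)-2,2-dimethyl-2H-chromen-6-yl]-3-(4-methoxyphenyl)prop-2-en-1-one, via 6-lithiochromene 13 (not isolated), via lithium hemiaminal 14 (not isolated)
Conditions: n-BuLi (1.05 equiv), THF, −20 → 0 °C; then 12 (1.0 equiv), −78 → 0 °C; sat. aq. NH4Cl
Reagents that add atoms: n-butyllithium, [Li]CCCC (lithium in 13 and 14 only)
Why: Directed ortho-metalation followed by Weinreb ketone synthesis: C6–H lies between OMOM and OMe, the chelating MOM group is the strongest director present and its side chain is turned toward C6 by the peri C4–H, so n-BuLi should be delivered to C6 in preference to C8, and the hard aryllithium 13 then adds 1,2 to amide 12 to give the chelated adduct 14, which survives until the quench and so rules out over-addition while the E geometry is carried over from 10.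

Step 9
Reactants: 15 (E)-1-[7-methoxy-5-(methoxymethoxy)-2,2-dimethyl-2H-chromen-6-yl]-3-(4-methoxyphenyl)prop-2-en-1-one
Product: 16 (E)-1-(5-hydroxy-7-methoxy-2,2-dimethyl-2H-chromen-6-yl)-3-(4-methoxyphenyl)prop-2-en-1-one
Conditions: 3 M aq. HCl, MeOH, rt → 40 °C
Reagents that add atoms: none
Why: Acid-catalysed acetal hydrolysis: a MOM ether ortho to an aryl ketone is cleaved with particular ease because the released phenol is stabilised by a hydrogen bond to the carbonyl oxygen, so dilute HCl in MeOH should suffice and leave the methyl ethers, the 2,2-dimethylchromene and the E enone intact, the same hydrogen bond and a short contact time holding back oxa-Michael closure to the flavanone.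

Compound list
1 | 2,4,6-trihydroxybenzaldehyde | O=Cc1c(O)cc(O)cc1O | starting material
2 | 2,6-dihydroxy-4-methoxybenzaldehyde | O=Cc1c(O)cc(OC)cc1O | intermediate
3 | 3-chloro-3-methylbut-1-yne | C#CC(C)(C)Cl | starting material
4 | 2-hydroxy-4-methoxy-6-[(2-methylbut-3-yn-2-yl)oxy]benzaldehyde | O=Cc1c(O)cc(OC)cc1OC(C)(C)C#C | intermediate
5 | 2-hydroxy-4-methoxy-6-[(2-methylbut-3-en-2-yl)oxy]benzaldehyde | O=Cc1c(O)cc(OC)cc1OC(C)(C)C=C | intermediate
6 | sodium 2-formyl-5-methoxy-3-[(2-methylbut-3-en-2-yl)oxy]phenolate (not isolated) | [Na+].[O-]c1cc(OC)cc(OC(C)(C)C=C)c1C=O | intermediate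
7 | 4-methoxy-2-(methoxymethoxy)-6-[(2-methylbut-3-en-2-yl)oxy]benzaldehyde | O=Cc1c(OCOC)cc(OC)cc1OC(C)(C)C=C | intermediate
8 | 2-ethenyl-5-methoxy-1-(methoxymethoxy)-3-[(2-methylbut-3-en-2-yl)oxy]benzene | C=Cc1c(OCOC)cc(OC)cc1OC(C)(C)C=C | intermediate
9 | 7-methoxy-5-(methoxymethoxy)-2,2-dimethyl-2H-chromene | COc1cc(OCOC)c2C=CC(C)(C)Oc2c1 | intermediate
10 | (E)-4-methoxycinnamic acid | COc1ccc(/C=C/C(=O)O)cc1 | starting material
11 | (E)-1-(1H-imidazol-1-yl)-3-(4-methoxyphenyl)prop-2-en-1-one (not isolated) | COc1ccc(/C=C/C(=O)n2ccnc2)cc1 | intermediate
12 | (E)-N-methoxy-3-(4-methoxyphenyl)-N-methylprop-2-enamide | COc1ccc(/C=C/C(=O)N(C)OC)cc1 | intermediate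
13 | [7-methoxy-5-(methoxymethoxy)-2,2-dimethyl-2H-chromen-6-yl]lithium (not isolated) | [Li]c1c(OC)cc2c(c1OCOC)C=CC(C)(C)O2 | intermediate
14 | lithium (E)-1-[methoxy(methyl)amino]-1-[7-methoxy-5-(methoxymethoxy)-2,2-dimethyl-2H-chromen-6-yl]-3-(4-methoxyphenyl)prop-2-en-1-olate (racemic, not isolated) | COc1ccc(/C=C/C(O[Li])(N(C)OC)c2c(OC)cc3c(c2OCOC)C=CC(C)(C)O3)cc1 | intermediate
15 | (E)-1-[7-methoxy-5-(methoxymethoxy)-2,2-dimethyl-2H-chromen-6-yl]-3-(4-methoxyphenyl)prop-2-en-1-one | COc1ccc(/C=C/C(=O)c2c(OC)cc3c(c2OCOC)C=CC(C)(C)O3)cc1 | intermediate
16 | (E)-1-(5-hydroxy-7-methoxy-2,2-dimethyl-2H-chromen-6-yl)-3-(4-methoxyphenyl)prop-2-en-1-one | COc1ccc(/C=C/C(=O)c2c(OC)cc3c(c2O)C=CC(C)(C)O3)cc1 | target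

Total step count: 9. Longest linear sequence: 8 (steps 1 to 6, 8 and 9). Step 7 is a one-step side branch.

Steps most likely to fail

**1. Step 6.**
- What may go wrong: initiation and turnover may be slow at two crowded alkenes. Catalyst decay and intermolecular metathesis could then overtake ring closure, while a higher temperature would open the way to sigmatropic rearrangement of the ether.
- Fallback: it sets out from 2 and comes back to the route at 9.
- One of the two equivalent hydroxyls of 2 is masked with MOMCl (1 equiv) and iPr2NEt in CH2Cl2 to give 2-hydroxy-4-methoxy-6-(methoxymethoxy)benzaldehyde F1.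
- Excess 2-methylprop-1-enylmagnesium bromide in THF at 0 °C adds to the formyl group and gives racemic 2-(1-hydroxy-3-methylbut-2-en-1-yl)-5-methoxy-3-(methoxymethoxy)phenol F2.
- Gentle heating in toluene expels water to give the ortho-quinone methide (Z)-3-methoxy-5-(methoxymethoxy)-6-(3-methylbut-2-en-1-ylidene)cyclohexa-2,4-dien-1-one F3. Its oxa-6π electrocyclisation closes the pyran ring at O1–C2 and delivers 9.
- C4 still stems from the formyl carbon and the symmetry argument still holds, but the ring is closed by a pericyclic step and not by metathesis.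

**2. Step 8.**
- What may go wrong: deprotonation at C8 may compete with deprotonation at C6. The doubly ortho-substituted aryllithium may also add slowly, or in conjugate fashion, to the unsaturated amide.
- Fallback: it sets out from 9 (with acid 10) and comes back to the route at 16.
- The MOM ether of 9 is hydrolysed (aq. HCl, MeOH, rt) to 7-methoxy-2,2-dimethyl-2H-chromen-5-ol F4.
- Acid 10 is converted with (COCl)2 and catalytic DMF into (E)-4-methoxycinnamoyl chloride F5.
- EtMgBr in Et2O, followed by exchange of the solvent for toluene, turns F4 into bromomagnesium 7-methoxy-2,2-dimethyl-2H-chromen-5-olate F6, which is treated with F5 at rt.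
- In this ortho-coordinated Friedel–Crafts acylation of a magnesium phenolate the metal binds both the phenolate oxygen and the acyl chloride, so it can hand the acyl group only to an ortho carbon. C4a is substituted and C8 is para, so C6 is the sole site.
- No lithiation is needed and no protecting group has to be taken off the chalcone.

**3. Step 2.**
- What may go wrong: substitution by a weakly nucleophilic, hydrogen-bonded phenoxide may be slow, with dehydrochlorination of 3 and double alkylation as competing processes.
- Fallback: it sets out from 2 and comes back to the route at 5, so step 3 also drops out.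
- Commercial 2-methylbut-3-en-2-ol is converted with n-BuLi and Boc2O in THF into tert-butyl 2-methylbut-3-en-2-yl carbonate F7.
- With Pd(PPh3)4 (catalytic) in THF at 0 °C, F7 ionises to a 1,1-dimethyl-π-allylpalladium species with loss of CO2, and the tert-butoxide released deprotonates 2.
- Under kinetic control the phenoxide attacks the more substituted allyl terminus (Tsuji–Trost O-allylation) and gives the tertiary ether 5 directly.

Further compounds
F1 | step 6 | 2-hydroxy-4-methoxy-6-(methoxymethoxy)benzaldehyde | O=Cc1c(O)cc(OC)cc1OCOC
F2 | step 6 | 2-(1-hydroxy-3-methylbut-2-en-1-yl)-5-methoxy-3-(methoxymethoxy)phenol (racemic) | CC(C)=CC(O)c1c(O)cc(OC)cc1OCOC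
F3 | step 6 | (Z)-3-methoxy-5-(methoxymethoxy)-6-(3-methylbut-2-en-1-ylidene)cyclohexa-2,4-dien-1-one | CC(C)=C/C=C1\C(=O)C=C(OC)C=C1OCOC
F4 | step 8 | 7-methoxy-2,2-dimethyl-2H-chromen-5-ol | COc1cc(O)c2C=CC(C)(C)Oc2c1
F5 | step 8 | (E)-4-methoxycinnamoyl chloride | COc1ccc(/C=C/C(=O)Cl)cc1
F6 | step 8 | bromomagnesium 7-methoxy-2,2-dimethyl-2H-chromen-5-olate | COc1cc(O[Mg]Br)c2C=CC(C)(C)Oc2c1
F7 | step 2 | tert-butyl 2-methylbut-3-en-2-yl carbonate | C=CC(C)(C)OC(=O)OC(C)(C)C
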